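(The constants are those of an exercise; what happens was integrated by code.)

The reagent's fate in these flasks turns on one ratio: its loss to starting material over its loss on the catalyst.

    reagent + catalyst intermediate A → free catalyst + target (k1 = 3500 M⁻¹ s⁻¹)
    crystals ⇌ target, rate k2*(cs2 - [target]) while solid is left; crystals form when [target] > cs2 (cs2 = 2.0 mM, k2 = 0.38 s⁻¹)
    second substrate + free catalyst ⇌ catalyst intermediate B (K3 = 19000 M⁻¹, k3 = 13000 M⁻¹ s⁻¹)
    starting material + free catalyst ⇌ catalyst intermediate A (K4 = 84 M⁻¹, k4 = 460 M⁻¹ s⁻¹)
    starting material → decomposition product (k5 = 1.9 × 10⁻⁴ s⁻¹)
    reagent + catalyst intermediate B → free catalyst + second product (k6 = 1100 M⁻¹ s⁻¹)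
    starting material + reagent → uncatalysed product (k7 = 14 M⁻¹ s⁻¹)

common to all: reagent 0.600 equiv; free catalyst 5 mol%; time 1.5 min
- midnight: starting material 0.0050 M (fed, over 20 s); second substrate 1.00 equiv; all else is in the flask from the start; the feed brings no volume worth counting
- winter: starting material 0.0050 M; second substrate 1.00 equiv; everything together at the start
- autumn: starting material 0.0050 M; second substrate 1.00 equiv (fed, over 20 s); all else is in the flask from the start; the feed brings no volume worth counting

- what is said of target includes crystals
- crystals is a solid; its amount is given per volume of the solution
- run time (midnight): 1.5 min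

* the flask with the highest amount of uncatalysed product, in percent of the starting material charged ("all alike" if they lie within 1.5 percentage points) (midnight / winter / autumn / all alike)
* final uncatalysed product, as a percentage of the starting material charged, in midnight
* final uncatalysed product, as a percentage of the starting material charged, in winter
* final uncatalysed product, as a percentage of the starting material charged, in autumn

1. The puzzle: step 6 has a constant 78.6 times that of step 7, yet by the reckoning below winter loses 20.3% of its reagent to uncatalysed product.

2. Second substrate outbinds starting material, 95.0 against 0.420 for the bound-to-free ratio. So catalyst intermediate B, the resting state, holds nearly all of the 0.250 mM of catalyst. Reagent then decays pseudo-first-order with lifetime 3.64 s.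

3. At full charge k7[starting material]/(k6[catalyst intermediate B]) is 0.255; call it the leak ratio and write it ρ. Starting material outnumbers catalyst 20.0 to one, and this clears the puzzle. Reagent, at 0.600 equiv, stands below the 1.00 equiv of second substrate as the limiting reagent, so the uncatalysed product of a flask is the reagent charge times ρ/(1+ρ). For winter: 12.2%.

4. In midnight the feed runs longer than the reagent lifetime, 5.50 of them, so reagent meets a rising [starting material]. Averaging that ramp over the decay multiplies ρ by (τ/tf)(1−exp(−tf/τ)) = 0.181, giving 0.0461 and 2.64%.

5. In autumn second substrate arrives at 0.250 mM s⁻¹, against a demand of 0.825 mM s⁻¹. With reagent at its charge, catalyst intermediate B is reckoned near 0.0758 mM. Reagent drains catalyst intermediate A at 10.5 s⁻¹, faster than its back-rate of 5.48 s⁻¹, so a steady state, not the binding equilibrium, puts it near 0.0219 mM. Both routes together give a starting ratio of 0.437, and held through the run that ratio gives 18.3%. The ranking: autumn.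

6. The forecast says autumn, with 3.1%, 11.8% and 13.3% for midnight, winter and autumn, “which makes that call a close one”.

7. The simulation gives autumn, with 2.55% in midnight, 11.8% in winter and 14.1% in autumn. In midnight at 0.0374 min, reagent goes by catalyst intermediate B 34 times as fast as by step 7, where the inverse ramped leak ratio reads 35.0. For the neighbour of midnight with 1.2 mol% of free catalyst, the leak ratio becomes 1.06 and the lifetime 15.2 s, which reckons to 22.2%, and that flask holds 17.5%.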